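All runs come from a simulation with made-up constants.

Maple was charged with 4.00 times the initiator of oak, yet at 50.0 min its reading of monomer in chains is 7.50 times oak's, and both carry the same impurity.

| setting | oak | maple | flask |
|---|---|---|---|
| free monomer | 1.5 M | 1.5 M | 1.5 M |
| initiator | 2.1 mM | 8.4 mM | 4.2 mM |
| impurity | 1.3 mM | 1.3 mM | 1.3 mM |
| remark | run made earlier | run made earlier |  |
| time |  |  | 1.0 h |

- oak (time / min: monomer in chains / %, free monomer / %): 3.00: 0.1, 100.0; 10.0: 0, 100.0; 15.0: 0.7, 100.1; 25.0: 0.5, 100.0; 40.0: 1.0, 99.2; 50.0: 1.2, 98.9
- maple (time / min: monomer in chains / %, free monomer / %): 8.00: 0.1, 99.5; 15.0: 1.4, 98.5; 25.0: 3.3, 97.0; 30.0: 4.2, 95.6; 40.0: 6.5, 93.1; 50.0: 9.0, 90.3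

(each reading ± 0.3 percentage points)

* whether the average number of monomer units in a chain (chains begun, living or dead) reaches 80 by 1.0 h (yes / no)
* average number of monomer units in a chain (chains begun, living or dead) at 1.0 h

I suppose that the impurity destroys initiator one for one, which leaves the spare initiator S, the excess reagent of that titration: charge minus impurity, 7.10 mM in maple, 0.800 mM in oak and 2.90 mM in the flask. I test this on oak: scaling maple's 9.0 % by whole charges gives 2.25 %, scaling by S gives 1.01 %, and oak reads 1.2 % with a scatter of 0.3 percentage points, so I scale by S.

I continue maple's last rise to 1.0 h, which gives 11.5 %, and from this I take the turnover count n, the monomer units in chains per spare initiator at that time, 24.3. For the flask this means 4.70 % of the monomer in chains. The readings do not show chains, so the length is n divided by the share of S that begins one, and it passes 80 if that share is under 0.304.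

The forecast answers no with a length of 32, granting that the “impurity stoichiometry is a guess”, whereas my reckoning leaves that share open.

The flask gives yes and 258, passing 80 at 0.363 h.

    free monomer + living end → monomer in chains + living end, rate k1*[living end]*[free monomer] (k = 4.20 /M/min)
    free monomer + initiator → living end + monomer in chains (k = 0.00320 /M/min)
    initiator + impurity → spent initiator A (k = 5500 /M/min)
    initiator → spent initiator B (k = 0.0380 /min)

At 1.00 h the flask holds 5.11 % of monomer in chains, which is 26.4 units per spare initiator beside my 24.3, and its length is ten times that count. At that time the flask's spent initiator B stands at 0.00238 M against 2.97 × 10⁻⁴ M of living end, and that living end is a share of S of 0.103, less than 0.304.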